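**Plan**

- Retrosynthesis: the veratrate ester bond at C5–O is cut first and the C5 oxygen is traced back to an allylic C–H bond. The seven-membered ring is then cut at the C6=C7 double bond and the C8–C8a single bond, which removes C7–C8 as triphenyl(vinyl)phosphonium and leaves a cyclopentene with a 3-oxobutyl chain. The chain comes off at C3a–C4, and the cyclopentenone opens (metathesis) to an acyclic dienone made by auxiliary-controlled allylation.
- Forward order: five-membered ring (ring-closing metathesis), chain by carbonyl addition, seven-membered ring by the key step, then C5 oxidation, directed reduction and esterification.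
- Enabling feature: in the seven-membered ring the olefinic CH (C7) and its CH2 neighbour (C8) are a two-carbon bridge between C6, which can be a methyl-ketone carbonyl, and the quaternary ring-fusion carbon C8a, which can be a tertiary radical generated from the cyclopentene C=C. A vinylphosphonium salt is a radical acceptor at its CH2 end and a Wittig donor at its CH end.
- Stereochemistry: C3 from Evans alkylation; C3a from addition to the cyclopentenone anti to isopropyl; C8a in the key step (radical capture anti to OSiEt3 and isopropyl); C5 from hydride delivery directed by the C3a hydroxyl.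

Key step: step 10

Remark: azulene numbering is used for the bicyclic compounds (C3 isopropyl, C3a hydroxyl, C5 ester oxygen, C6 and C8a methyl). The target is read as the cis-fused (3R,3aS,5R,8aR) isomer, with 3a-OH, 8a-CH3 and isopropyl on one face and the C5 oxygen on the other.

**Route**

Step 1
Reactants: 1 (4R)-4-benzyl-1,3-oxazolidin-2-one; 2 3-methylbutanoyl chloride
Product: 3 (4R)-4-benzyl-3-(3-methylbutanoyl)-1,3-oxazolidin-2-one
Conditions: n-BuLi, THF, −78 °C; then 2, −78 to 0 °C
Reagents that add atoms: none
Why: N-acylation of the lithiated Evans oxazolidinone by the acid chloride, with no stereocenter touched.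

Step 2
Reactants: 3 (4R)-4-benzyl-3-(3-methylbutanoyl)-1,3-oxazolidin-2-one; 4 3-iodoprop-1-ene (allyl iodide)
Product: 5 (4R)-4-benzyl-3-[(2R)-2-(propan-2-yl)pent-4-enoyl]-1,3-oxazolidin-2-one
Conditions: NaN(SiMe3)2, THF, −78 °C; then 4
Reagents that add atoms: none
Why: Evans asymmetric alkylation, in which the chelated (Z)-sodium enolate is allylated on the face opposite the benzyl group, setting the (2R) isopropyl-bearing center that becomes C3 of the target.

Step 3
Reactants: 5 (4R)-4-benzyl-3-[(2R)-2-(propan-2-yl)pent-4-enoyl]-1,3-oxazolidin-2-one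
Product: 6 (2R)-2-(propan-2-yl)pent-4-enoic acid
Conditions: LiOH, H2O2, THF/H2O, 0 °C; then aq. Na2SO3; HCl to pH 2
Reagents that add atoms: hydrogen peroxide, OO
Why: Hydroperoxide cleavage of the Evans imide attacks the exocyclic carbonyl selectively and should not epimerise the α-center, with the auxiliary 1 recovered.

Step 4
Reactants: 6 (2R)-2-(propan-2-yl)pent-4-enoic acid; 7 N,O-dimethylhydroxylamine hydrochloride
Product: 8 (2R)-N-methoxy-N-methyl-2-(propan-2-yl)pent-4-enamide
Conditions: 1,1'-carbonyldiimidazole, CH2Cl2, rt; then 7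
Reagents that add atoms: none
Why: Weinreb amide formation through the acyl imidazolide, a neutral activation that should leave the α-stereocenter intact.

Step 5
Reactants: 8 (2R)-N-methoxy-N-methyl-2-(propan-2-yl)pent-4-enamide; 9 prop-1-en-2-ylmagnesium bromide
Product: 10 (4R)-2-methyl-4-(propan-2-yl)hepta-1,6-dien-3-one
Conditions: THF, 0 °C; inverse quench into cold aq. HCl
Reagents that add atoms: none
Why: Weinreb ketone synthesis, in which the chelated tetrahedral adduct persists until work-up, so over-addition is avoided and the α-center is never exposed to the Grignard reagent as a free ketone.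

Step 6
Reactants: 10 (4R)-2-methyl-4-(propan-2-yl)hepta-1,6-dien-3-one
Product: 11 (5R)-2-methyl-5-(propan-2-yl)cyclopent-2-en-1-one
Conditions: second-generation Grubbs catalyst (cat.), CH2Cl2, 40 °C
Reagents that add atoms: none
Why: Ring-closing metathesis between the allyl and the isopropenyl-ketone olefins closes the cyclopentenone with loss of ethene under neutral conditions that should not epimerise C5.

Step 7
Reactants: 11 (5R)-2-methyl-5-(propan-2-yl)cyclopent-2-en-1-one; 12 but-3-en-1-ylmagnesium bromide
Product: 13 (1S,5R)-1-(but-3-en-1-yl)-2-methyl-5-(propan-2-yl)cyclopent-2-en-1-ol (hydroxyl cis to isopropyl)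
Conditions: CeCl3, THF, −78 °C
Reagents that add atoms: none
Why: Organocerium 1,2-addition suppresses enolisation and conjugate addition, and attack on the carbonyl face opposite the adjacent isopropyl group sets the carbinol center (future C3a) with the hydroxyl cis to isopropyl.

Step 8
Reactants: 13 (1S,5R)-1-(but-3-en-1-yl)-2-methyl-5-(propan-2-yl)cyclopent-2-en-1-ol
Product: 14 {[(1S,5R)-1-(but-3-en-1-yl)-2-methyl-5-(propan-2-yl)cyclopent-2-en-1-yl]oxy}triethylsilane
Conditions: Et3SiOTf, 2,6-lutidine, CH2Cl2, −78 to 0 °C
Reagents that add atoms: triethylsilyl trifluoromethanesulfonate, CC[Si](CC)(CC)OS(=O)(=O)C(F)(F)F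
Why: Silylation of the hindered tertiary alcohol with a silyl triflate and a hindered base; the ether blocks hydroxyl participation in steps 9 and 10 and adds bulk to the oxygen-bearing face.

Step 9
Reactants: 14 {[(1S,5R)-1-(but-3-en-1-yl)-2-methyl-5-(propan-2-yl)cyclopent-2-en-1-yl]oxy}triethylsilane
Product: 15 4-[(1S,5R)-2-methyl-5-(propan-2-yl)-1-(triethylsilyloxy)cyclopent-2-en-1-yl]butan-2-one
Conditions: PdCl2 (cat.), Cu(OAc)2 (cat.), O2 (1 atm), DMA/H2O, rt
Reagents that add atoms: water, O
Why: Tsuji–Wacker oxidation converts the terminal olefin into the methyl ketone by Markovnikov hydroxypalladation, while the trisubstituted ring olefin is inert and the acetate-buffered medium should spare the silyl ether.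

Step 10
Reactants: 15 4-[(1S,5R)-2-methyl-5-(propan-2-yl)-1-(triethylsilyloxy)cyclopent-2-en-1-yl]butan-2-one; 16 triphenyl(vinyl)phosphonium bromide
Product: 19 triethyl{[(3R,3aS,8aR)-6,8a-dimethyl-3-(propan-2-yl)-1,2,3,3a,4,5,8,8a-octahydroazulen-3a-yl]oxy}silane, via phosphonium bromide 17 (not isolated), via ylide 18 (not isolated)
Conditions: Fe(acac)3 (cat.), PhSiH3, 16 (2 equiv), i-PrOH/CH2Cl2, 35 °C; then evaporation, THF (high dilution), KN(SiMe3)2, −78 °C to rt
Reagents that add atoms: none
Why: Proposed new method: iron-hydride hydrogen-atom transfer to the trisubstituted ring olefin of 15 places H on the CH carbon and leaves a tertiary radical at the methyl-bearing carbon, which adds to the CH2 terminus of 16; the α-phosphonio radical is reduced by divalent iron and protonated to salt 17, and KN(SiMe3)2 then forms ylide 18, which olefinates the methyl ketone. The closest known reaction types are the Fe(acac)3/PhSiH3 Giese coupling of unactivated olefins with acceptor olefins, the photoredox addition of alkyl radicals to vinylphosphonium salts followed by Wittig olefination, and the Schweizer annulation, in which a two-electron nucleophile takes the place of the radical. The seven-membered ring closes by intramolecular Wittig reaction, a 7-exo-trig attack of the ylide carbon on the ketone followed by loss of Ph3PO from the oxaphosphetane, which can only give the endocyclic trisubstituted olefin. The new quaternary center C8a is set in the radical addition under substrate control: the acceptor should approach anti to the vicinal OSiEt3 group (which the cis isopropyl group pushes over that face) and anti to the isopropyl group itself, so the phosphonioethyl arm ends up cis to the oxobutyl chain and the ring fusion is cis. The step needs Markovnikov hydrogen-atom transfer (secured by the trisubstituted olefin, the only olefin left in 15), intermolecular radical capture in preference to the reversible 5-exo addition to the tethered ketone (secured by the excess of the strongly electrophilic acceptor), and ring closure in preference to intermolecular olefination by ylides from surplus 16 (secured by high dilution in the base stage).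

Step 11
Reactants: 19 triethyl{[(3R,3aS,8aR)-6,8a-dimethyl-3-(propan-2-yl)-1,2,3,3a,4,5,8,8a-octahydroazulen-3a-yl]oxy}silane
Product: 20 (3R,3aS,8aR)-6,8a-dimethyl-3-(propan-2-yl)-1,2,3,3a,4,5,8,8a-octahydroazulen-3a-ol
Conditions: Bu4NF, THF, rt to 50 °C
Reagents that add atoms: none
Why: Fluoride-mediated cleavage of the tertiary silyl ether, which should not affect the olefin or any stereocenter.

Step 12
Reactants: 20 (3R,3aS,8aR)-6,8a-dimethyl-3-(propan-2-yl)-1,2,3,3a,4,5,8,8a-octahydroazulen-3a-ol
Product: 21 (3R,3aS,8aR)-6,8a-dimethyl-3-(propan-2-yl)-1,2,3,3a,4,5,8,8a-octahydroazulene-3a,5-diol (mixture of C5 epimers, used as such)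
Conditions: SeO2 (cat.), t-BuOOH, CH2Cl2, rt
Reagents that add atoms: tert-butyl hydroperoxide, CC(C)(C)OO
Why: Riley allylic hydroxylation (ene reaction then [2,3]-sigmatropic shift) should oxidise at the more substituted olefin terminus and there prefer the ring CH2 (C5) over the methyl group, while C8 sits on the less substituted terminus next to the quaternary C8a; the C5 configuration does not matter because step 13 erases it.

Step 13
Reactants: 21 (3R,3aS,8aR)-6,8a-dimethyl-3-(propan-2-yl)-1,2,3,3a,4,5,8,8a-octahydroazulene-3a,5-diol (C5 epimers)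
Product: 22 (3R,3aS,8aR)-3a-hydroxy-6,8a-dimethyl-3-(propan-2-yl)-2,3,3a,4,8,8a-hexahydroazulen-5(1H)-one
Conditions: MnO2 (excess), CH2Cl2, rt
Reagents that add atoms: none
Why: MnO2 oxidises only the allylic secondary alcohol, so both C5 epimers should converge on one enone while the tertiary alcohol stays untouched under neutral conditions that avoid retro-aldol cleavage or dehydration.

Step 14
Reactants: 22 (3R,3aS,8aR)-3a-hydroxy-6,8a-dimethyl-3-(propan-2-yl)-2,3,3a,4,8,8a-hexahydroazulen-5(1H)-one
Product: 23 (3R,3aS,5R,8aR)-6,8a-dimethyl-3-(propan-2-yl)-1,2,3,3a,4,5,8,8a-octahydroazulene-3a,5-diol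
Conditions: Me4NBH(OAc)3, MeCN/AcOH, −30 to 0 °C
Reagents that add atoms: none
Why: Evans–Saksena hydroxyl-directed reduction, in which the C3a hydroxyl exchanges onto boron and delivers hydride intramolecularly to the carbonyl face on its own side (1,2-reduction), so the new C5 hydroxyl should end up trans to the C3a hydroxyl, the (5R) configuration.

Step 15
Reactants: 23 (3R,3aS,5R,8aR)-6,8a-dimethyl-3-(propan-2-yl)-1,2,3,3a,4,5,8,8a-octahydroazulene-3a,5-diol; 24 3,4-dimethoxybenzoyl chloride
Product: 25 (3R,3aS,5R,8aR)-3a-hydroxy-6,8a-dimethyl-3-(propan-2-yl)-1,2,3,3a,4,5,8,8a-octahydroazulen-5-yl 3,4-dimethoxybenzoate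
Conditions: Et3N, DMAP (cat.), CH2Cl2, 0 °C to rt
Reagents that add atoms: none
Why: DMAP-catalysed acylation of the secondary allylic hydroxyl with retention at C5 (the C–O bond is not broken), while the hindered tertiary ring-fusion hydroxyl should not react.

**Compound list**

1 | (4R)-4-benzyl-1,3-oxazolidin-2-one | O=C1N[C@H](Cc2ccccc2)CO1 | starting material
2 | 3-methylbutanoyl chloride | CC(C)CC(=O)Cl | starting material
3 | (4R)-4-benzyl-3-(3-methylbutanoyl)-1,3-oxazolidin-2-one | CC(C)CC(=O)N1[C@H](Cc2ccccc2)COC1=O | intermediate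
4 | 3-iodoprop-1-ene (allyl iodide) | C=CCI | starting material
5 | (4R)-4-benzyl-3-[(2R)-2-(propan-2-yl)pent-4-enoyl]-1,3-oxazolidin-2-one | O=C([C@@H](C(C)C)CC=C)N1[C@H](Cc2ccccc2)COC1=O | intermediate
6 | (2R)-2-(propan-2-yl)pent-4-enoic acid | OC(=O)[C@@H](C(C)C)CC=C | intermediate
7 | N,O-dimethylhydroxylamine hydrochloride | CNOC.Cl | starting material
8 | (2R)-N-methoxy-N-methyl-2-(propan-2-yl)pent-4-enamide | CON(C)C(=O)[C@@H](C(C)C)CC=C | intermediate
9 | prop-1-en-2-ylmagnesium bromide | C=C(C)[Mg]Br | starting material
10 | (4R)-2-methyl-4-(propan-2-yl)hepta-1,6-dien-3-one | C=C(C)C(=O)[C@@H](C(C)C)CC=C | intermediate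
11 | (5R)-2-methyl-5-(propan-2-yl)cyclopent-2-en-1-one | O=C1[C@@H](C(C)C)CC=C1C | intermediate
12 | but-3-en-1-ylmagnesium bromide | C=CCC[Mg]Br | starting material
13 | (1S,5R)-1-(but-3-en-1-yl)-2-methyl-5-(propan-2-yl)cyclopent-2-en-1-ol | C=CCC[C@]1(O)[C@@H](C(C)C)CC=C1C | intermediate
14 | {[(1S,5R)-1-(but-3-en-1-yl)-2-methyl-5-(propan-2-yl)cyclopent-2-en-1-yl]oxy}triethylsilane | C=CCC[C@]1(O[Si](CC)(CC)CC)[C@@H](C(C)C)CC=C1C | intermediate
15 | 4-[(1S,5R)-2-methyl-5-(propan-2-yl)-1-(triethylsilyloxy)cyclopent-2-en-1-yl]butan-2-one | CC(=O)CC[C@]1(O[Si](CC)(CC)CC)[C@@H](C(C)C)CC=C1C | intermediate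
16 | triphenyl(vinyl)phosphonium bromide | C=C[P+](c1ccccc1)(c1ccccc1)c1ccccc1.[Br-] | starting material
17 | {2-[(1R,2S,3R)-1-methyl-2-(3-oxobutyl)-3-(propan-2-yl)-2-(triethylsilyloxy)cyclopentyl]ethyl}triphenylphosphonium bromide | CC(=O)CC[C@]1(O[Si](CC)(CC)CC)[C@@H](C(C)C)CC[C@]1(C)CC[P+](c1ccccc1)(c1ccccc1)c1ccccc1.[Br-] | intermediate
18 | 4-[(1S,2R,5R)-2-methyl-5-(propan-2-yl)-1-(triethylsilyloxy)-2-[2-(triphenyl-λ5-phosphanylidene)ethyl]cyclopentyl]butan-2-one (ylide of 17) | CC(=O)CC[C@]1(O[Si](CC)(CC)CC)[C@@H](C(C)C)CC[C@]1(C)CC=P(c1ccccc1)(c1ccccc1)c1ccccc1 | intermediate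
19 | triethyl{[(3R,3aS,8aR)-6,8a-dimethyl-3-(propan-2-yl)-1,2,3,3a,4,5,8,8a-octahydroazulen-3a-yl]oxy}silane | C1C[C@]2(O[Si](CC)(CC)CC)[C@@H](C(C)C)CC[C@]2(C)CC=C1C | intermediate
20 | (3R,3aS,8aR)-6,8a-dimethyl-3-(propan-2-yl)-1,2,3,3a,4,5,8,8a-octahydroazulen-3a-ol | C1C[C@]2(O)[C@@H](C(C)C)CC[C@]2(C)CC=C1C | intermediate
21 | (3R,3aS,8aR)-6,8a-dimethyl-3-(propan-2-yl)-1,2,3,3a,4,5,8,8a-octahydroazulene-3a,5-diol, both C5 epimers | OC1C[C@]2(O)[C@@H](C(C)C)CC[C@]2(C)CC=C1C | intermediate
22 | (3R,3aS,8aR)-3a-hydroxy-6,8a-dimethyl-3-(propan-2-yl)-2,3,3a,4,8,8a-hexahydroazulen-5(1H)-one | O=C1C[C@]2(O)[C@@H](C(C)C)CC[C@]2(C)CC=C1C | intermediate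
23 | (3R,3aS,5R,8aR)-6,8a-dimethyl-3-(propan-2-yl)-1,2,3,3a,4,5,8,8a-octahydroazulene-3a,5-diol | O[C@@H]1C[C@]2(O)[C@@H](C(C)C)CC[C@]2(C)CC=C1C | intermediate
24 | 3,4-dimethoxybenzoyl chloride | COc1ccc(C(=O)Cl)cc1OC | starting material
25 | (3R,3aS,5R,8aR)-3a-hydroxy-6,8a-dimethyl-3-(propan-2-yl)-1,2,3,3a,4,5,8,8a-octahydroazulen-5-yl 3,4-dimethoxybenzoate | COc1ccc(C(=O)O[C@@H]2C[C@]3(O)[C@@H](C(C)C)CC[C@]3(C)CC=C2C)cc1OC | target

**Step count and risks**

Total step count: 15. Longest linear sequence: 15 steps (from 1 to 25; compounds 2, 4, 7, 9, 12, 16 and 24 are bought).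

Steps most likely to fail:

Step 10 (carries the new-method label). The tertiary radical may be captured on the wrong face, may be intercepted by the tethered ketone (reductive cyclisation to a cyclopentanol), or the base stage may be diverted into intermolecular olefination by ylides formed from surplus phosphonium salt. The fallback uses known chemistry only, sets out from 11 and comes back at 20. Enone 11 is submitted to Stork reductive alkylation (Li, liquid NH3, THF, −78 °C, then allyl bromide); the regiodefined enolate should be allylated anti to the isopropyl group to give (2R,5R)-2-methyl-5-(propan-2-yl)-2-(prop-2-en-1-yl)cyclopentan-1-one F1. CeCl3-mediated addition of (3-methylbut-3-en-1-yl)magnesium bromide, again anti to isopropyl, should give (1S,2R,5R)-2-methyl-1-(3-methylbut-3-en-1-yl)-5-(propan-2-yl)-2-(prop-2-en-1-yl)cyclopentan-1-ol F2. Ring-closing metathesis with the second-generation Grubbs catalyst then closes the seven-membered ring at C6=C7 and delivers 20. Here the quaternary center is set by polar enolate alkylation and the ring by metathesis instead of by radical capture and olefination.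

Step 12. The ene reaction may compete at the vinylic methyl group or at C8, the product may be over-oxidised, or conversion may stall next to the ring fusion. The fallback installs the C5 oxygen before ring closure; it sets out from 15 and comes back at 21. Ketone 15 is silylated under equilibrating conditions (Et3SiCl, NaI, Et3N, MeCN) to the more substituted enol ether, triethyl{[(2Z)-4-[(1S,5R)-2-methyl-5-(propan-2-yl)-1-(triethylsilyloxy)cyclopent-2-en-1-yl]but-2-en-2-yl]oxy}silane F3. Rubottom oxidation (one equivalent of mCPBA, NaHCO3, CH2Cl2, −20 °C; the enol ether should react before the ring olefin) gives, after 1,4-silyl shift, 3-(triethylsilyloxy)-4-[(1S,5R)-2-methyl-5-(propan-2-yl)-1-(triethylsilyloxy)cyclopent-2-en-1-yl]butan-2-one F4 as a mixture of epimers. The conditions of step 10 then close the ring to the 3a,5-bis(triethylsilyl) ether of 21 F5, and Bu4NF gives 21.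

Step 14. Exchange of the hindered tertiary hydroxyl onto boron may be slow, so that hydride delivery is no longer intramolecular and the facial selectivity or the 1,2-selectivity is lost. The fallback replaces substrate direction by reagent control; it sets out from 22 and comes back at 23 without any new compound. CBS reduction of 22 with (S)-2-methyl-CBS-oxazaborolidine and BH3·SMe2 (excess, to allow for the free hydroxyl) is used. The α-methyl alkenyl carbon C6 takes the place of the large group, as the aryl group does in aryl alkyl ketones, which should give the (5R) carbinol 23.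

Further compounds
F1 | step 10 | (2R,5R)-2-methyl-5-(propan-2-yl)-2-(prop-2-en-1-yl)cyclopentan-1-one | O=C1[C@@H](C(C)C)CC[C@]1(C)CC=C
F2 | step 10 | (1S,2R,5R)-2-methyl-1-(3-methylbut-3-en-1-yl)-5-(propan-2-yl)-2-(prop-2-en-1-yl)cyclopentan-1-ol | C=C(C)CC[C@]1(O)[C@@H](C(C)C)CC[C@]1(C)CC=C
F3 | step 12 | triethyl{[(2Z)-4-[(1S,5R)-2-methyl-5-(propan-2-yl)-1-(triethylsilyloxy)cyclopent-2-en-1-yl]but-2-en-2-yl]oxy}silane | C/C(O[Si](CC)(CC)CC)=C/C[C@]1(O[Si](CC)(CC)CC)[C@@H](C(C)C)CC=C1C
F4 | step 12 | 3-(triethylsilyloxy)-4-[(1S,5R)-2-methyl-5-(propan-2-yl)-1-(triethylsilyloxy)cyclopent-2-en-1-yl]butan-2-one, both C3 epimers | CC(=O)C(O[Si](CC)(CC)CC)C[C@]1(O[Si](CC)(CC)CC)[C@@H](C(C)C)CC=C1C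
F5 | step 12 | 3a,5-bis(triethylsilyl) ether of 21, both C5 epimers | CC[Si](CC)(CC)OC1C[C@]2(O[Si](CC)(CC)CC)[C@@H](C(C)C)CC[C@]2(C)CC=C1C
F0 | step 14 | none | none
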